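**Retrosynthetic overview**
1. The target, 3-docosyl-1H-pyrrole-2-carbaldehyde, is traced back to its N-tosyl derivative 11; the N–S bond is cleaved last.
2. Key disconnection: the C10′–C11′ bond of the side chain (C1′ on ring carbon C3, C22′ the methyl end). A mixed Kolbe electrolysis joins tridecanoic acid 8 and 11-(2-formyl-1-tosylpyrrol-3-yl)undecanoic acid 7 by twofold anodic decarboxylation and radical–radical coupling.
3. Enabling feature: the chain is an unbranched run of 21 CH2 groups and one CH3, so C10′ and C11′ are both plain primary carbons, ideal Kolbe radicals. The pyrrole ring (N1, C2–C5) lies nine CH2 groups away from C10′ and is deactivated by the N1-sulfonyl and C2-formyl groups.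
4. Acid 7 comes from a Sonogashira coupling at C3–Br of 3-bromo-1-tosylpyrrole-2-carbaldehyde 3 with undec-10-ynoic acid 4, then saturation of the alkyne; 3 comes from 3-bromo-1H-pyrrole-2-carbaldehyde 1.
5. Rings: none is formed in the route; the pyrrole ring is bought intact and elaborated first at N1, then at C3.

Key step: step 4

Remark: the target has no stereocentre and is achiral, so no step needs stereocontrol; 3-bromo-1H-pyrrole-2-carbaldehyde is taken as a catalogue building block.

Step 1
Reactants: 1 3-bromo-1H-pyrrole-2-carbaldehyde
Product: 3 3-bromo-1-tosyl-1H-pyrrole-2-carbaldehyde, via sodium 3-bromo-2-formylpyrrol-1-ide 2 (not isolated)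
Conditions: NaH (1.2 equiv), THF, 0 °C; then TsCl (1.1 equiv), 0 °C to rt
Reagents that add atoms: p-toluenesulfonyl chloride, Cc1ccc(cc1)S(Cl)(=O)=O
Why: N-sulfonylation of a pyrrolide anion; the N–H, acidified by the 2-formyl and 3-bromo groups, should be deprotonated cleanly by NaH and the anion sulfonylated on nitrogen.

Step 2
Reactants: 3 3-bromo-1-tosyl-1H-pyrrole-2-carbaldehyde; 4 undec-10-ynoic acid
Product: 5 11-(2-formyl-1-tosyl-1H-pyrrol-3-yl)undec-10-ynoic acid
Conditions: Pd(PPh3)2Cl2 (5 mol%), CuI (10 mol%), Et3N (5 equiv), degassed DMF, 60 °C; 1 M HCl work-up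
Reagents that add atoms: none
Why: Sonogashira coupling; oxidative addition into the C3–Br bond should be eased by the ortho-formyl and N-sulfonyl acceptors, and the carboxylic acid is carried as its triethylammonium salt.

Step 3
Reactants: 5 11-(2-formyl-1-tosyl-1H-pyrrol-3-yl)undec-10-ynoic acid
Product: 7 11-(2-formyl-1-tosyl-1H-pyrrol-3-yl)undecanoic acid, via (Z)-11-(2-formyl-1-tosyl-1H-pyrrol-3-yl)undec-10-enoic acid 6 (not isolated)
Conditions: H2 (1 atm), 10% Pd/C, Ph2S (cat.), EtOAc, rt
Reagents that add atoms: none
Why: Heterogeneous catalytic hydrogenation; sulfide-poisoned Pd/C should saturate the alkyne through the cis-alkene while leaving the aryl aldehyde and the N–S bond untouched.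

Step 4
Reactants: 7 11-(2-formyl-1-tosyl-1H-pyrrol-3-yl)undecanoic acid; 8 tridecanoic acid
Product: 11 3-docosyl-1-tosyl-1H-pyrrole-2-carbaldehyde, via dodecyl radical 9 (not isolated), via 10-(2-formyl-1-tosyl-1H-pyrrol-3-yl)decyl radical 10 (not isolated)
Conditions: 7 (1 equiv), 8 (6 equiv), KOH (5 mol% of total acid), MeOH, 45–50 °C, undivided cell, smooth Pt anode and cathode, constant current ca. 0.3 A cm⁻², stopped before the bulk turns alkaline
Reagents that add atoms: none
Why: At the platinum anode each carboxylate is oxidised by one electron and loses CO2 to give the primary radicals 9 and 10, which combine in the carboxylate-covered layer at the electrode to form the C10′–C11′ bond of the docosyl chain. The closest known reaction type is the mixed (crossed) Kolbe electrolysis of a fatty acid with an ω-functionalised alkanoic acid, the classical anodic decarboxylative radical coupling. No ring is closed and no stereocentre is formed, so neither a mode of closure nor a controlling element is needed. Cross- over homo-coupling is secured statistically by the six-fold excess of the cheap acid 8, so that radical 10 should meet mainly radical 9, and the homo-dimer tetracosane is a hydrocarbon that a silica plug should remove. Radical coupling over the cationic (Hofer–Moest) pathway is secured by both radicals being primary, unbranched and free of α-heteroatoms, together with smooth platinum, high current density and a weakly acidic methanol electrolyte. Survival of the heteroaromatic ring is secured by the N-tosyl and C2-formyl groups, which should lift its oxidation potential above that of the carboxylates, and by the nine-methylene spacer, which rules out intramolecular attack of radical 10 on the ring.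

Step 5
Reactants: 11 3-docosyl-1-tosyl-1H-pyrrole-2-carbaldehyde
Product: 12 3-docosyl-1H-pyrrole-2-carbaldehyde
Conditions: 2 M aq. NaOH (3 equiv), THF/MeOH 1:1, rt; aq. NH4Cl work-up
Reagents that add atoms: none
Why: Hydrolytic cleavage of an activated sulfonamide; hydroxide attacks sulfur and the 2-formylpyrrolide is a good leaving group, so the N-tosyl group should come off at room temperature without touching the non-enolisable aldehyde.

**Compound list**
1 | 3-bromo-1H-pyrrole-2-carbaldehyde | O=Cc1[nH]ccc1Br | starting material
2 | sodium 3-bromo-2-formylpyrrol-1-ide | O=Cc1[n-]ccc1Br.[Na+] | intermediate (not isolated)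
3 | 3-bromo-1-tosyl-1H-pyrrole-2-carbaldehyde | O=Cc1c(Br)ccn1S(=O)(=O)c1ccc(C)cc1 | intermediate
4 | undec-10-ynoic acid | C#CCCCCCCCCC(=O)O | starting material
5 | 11-(2-formyl-1-tosyl-1H-pyrrol-3-yl)undec-10-ynoic acid | OC(=O)CCCCCCCCC#Cc1ccn(S(=O)(=O)c2ccc(C)cc2)c1C=O | intermediate
6 | (Z)-11-(2-formyl-1-tosyl-1H-pyrrol-3-yl)undec-10-enoic acid | OC(=O)CCCCCCCC/C=C\c1ccn(S(=O)(=O)c2ccc(C)cc2)c1C=O | intermediate (not isolated)
7 | 11-(2-formyl-1-tosyl-1H-pyrrol-3-yl)undecanoic acid | OC(=O)CCCCCCCCCCc1ccn(S(=O)(=O)c2ccc(C)cc2)c1C=O | intermediate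
8 | tridecanoic acid | CCCCCCCCCCCCC(=O)O | starting material
9 | dodecyl radical | CCCCCCCCCCC[CH2] | intermediate (not isolated)
10 | 10-(2-formyl-1-tosyl-1H-pyrrol-3-yl)decyl radical | [CH2]CCCCCCCCCc1ccn(S(=O)(=O)c2ccc(C)cc2)c1C=O | intermediate (not isolated)
11 | 3-docosyl-1-tosyl-1H-pyrrole-2-carbaldehyde | CCCCCCCCCCCCCCCCCCCCCCc1ccn(S(=O)(=O)c2ccc(C)cc2)c1C=O | intermediate
12 | 3-docosyl-1H-pyrrole-2-carbaldehyde | CCCCCCCCCCCCCCCCCCCCCCc1cc[nH]c1C=O | target

**Step count**
Total steps: 5. Longest linear sequence: 5 steps (from compound 1).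

**Steps most likely to fail**

Step 4 (mixed Kolbe electrolysis). What may go wrong: anodic over-oxidation, either of the radicals to cations or of the heteroaromatic ring; passivation of the anode by the waxy products; and loss of material to statistical homo-coupling. The fallback forms the same C10′–C11′ bond as an alkene by olefin cross-metathesis; it sets out from compound 3 and comes back at compound 11. Negishi coupling of 3 with undec-10-en-1-ylzinc bromide F1 (from 11-bromoundec-1-ene, Zn dust and LiCl in THF; Pd(OAc)2/SPhos, THF, rt to 40 °C) should give 3-(undec-10-en-1-yl)-1-tosyl-1H-pyrrole-2-carbaldehyde F2. Cross-metathesis of F2 with an excess of tridec-1-ene (Grubbs second-generation catalyst, CH2Cl2, 40 °C) should give 3-[(E)-docos-10-en-1-yl]-1-tosyl-1H-pyrrole-2-carbaldehyde F3, as an E/Z mixture whose geometry is irrelevant. Hydrogenation of F3 under the conditions of step 3 returns to the route at 11.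

Step 2 (Sonogashira coupling). What may go wrong: slow oxidative addition at the C3–Br bond crowded by the formyl group, copper-mediated oxidative dimerisation of the alkyne, and sequestration of copper by the carboxylate. The fallback attaches the saturated chain directly by an sp2–sp3 coupling; it sets out from compound 3 and comes back at compound 7, bypassing step 3 as well. tert-Butyl 11-bromoundecanoate F4 (from 11-bromoundecanoic acid and tert-butyl 2,2,2-trichloroacetimidate) is converted with Zn dust and LiCl in THF into (11-tert-butoxy-11-oxoundecyl)zinc bromide F5. Negishi coupling of F5 with 3 (Pd(OAc)2/SPhos, THF, rt to 40 °C) should give tert-butyl 11-(2-formyl-1-tosyl-1H-pyrrol-3-yl)undecanoate F6. TFA in CH2Cl2 then cleaves the tert-butyl ester to acid 7 without touching the N-tosyl group.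

Step 3 (hydrogenation). What may go wrong: over-reduction of the formyl group, which is no longer a vinylogous formamide once the nitrogen is sulfonylated, or stalling at the alkene through catalyst poisoning. The fallback changes the order of protecting-group operations; it sets out from compound 5 and comes back at compound 7. The tosyl group is first removed (aq. NaOH, THF/MeOH, rt) to give 11-(2-formyl-1H-pyrrol-3-yl)undec-10-ynoic acid F7, whose formyl group is a vinylogous formamide and should resist hydrogenation. Hydrogenation (H2, Pd/C, MeOH) should then give 11-(2-formyl-1H-pyrrol-3-yl)undecanoic acid F8. Re-sulfonylation on nitrogen (NaH 2.2 equiv, THF, then TsCl 1.05 equiv; aqueous work-up hydrolyses any mixed anhydride) returns to the route at 7.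

**Further compounds**
F1 | step 4 | undec-10-en-1-ylzinc bromide | C=CCCCCCCCCC[Zn]Br
F2 | step 4 | 3-(undec-10-en-1-yl)-1-tosyl-1H-pyrrole-2-carbaldehyde | C=CCCCCCCCCCc1ccn(S(=O)(=O)c2ccc(C)cc2)c1C=O
F3 | step 4 | 3-[(E)-docos-10-en-1-yl]-1-tosyl-1H-pyrrole-2-carbaldehyde | CCCCCCCCCCC/C=C/CCCCCCCCCc1ccn(S(=O)(=O)c2ccc(C)cc2)c1C=O
F4 | step 2 | tert-butyl 11-bromoundecanoate | CC(C)(C)OC(=O)CCCCCCCCCCBr
F5 | step 2 | (11-tert-butoxy-11-oxoundecyl)zinc bromide | CC(C)(C)OC(=O)CCCCCCCCCC[Zn]Br
F6 | step 2 | tert-butyl 11-(2-formyl-1-tosyl-1H-pyrrol-3-yl)undecanoate | CC(C)(C)OC(=O)CCCCCCCCCCc1ccn(S(=O)(=O)c2ccc(C)cc2)c1C=O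
F7 | step 3 | 11-(2-formyl-1H-pyrrol-3-yl)undec-10-ynoic acid | OC(=O)CCCCCCCCC#Cc1cc[nH]c1C=O
F8 | step 3 | 11-(2-formyl-1H-pyrrol-3-yl)undecanoic acid | OC(=O)CCCCCCCCCCc1cc[nH]c1C=O
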